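# Synthesis proposal for (1S,4R,5S,6S)-5,6-dihydroxy-6-(hydroxymethyl)cyclohex-2-ene-1,4-diyl dibenzoate (16)

Ring atoms are numbered as in the target throughout: C1(OBz)–C2=C3–C4(OBz)–C5(OH)–C6(OH)(C7H2OH).

## The problem

The target 16 is a single cyclohexene ring whose carbons C1, C4, C5 and C6 all carry oxygen, with a hydroxymethyl arm (C7) on C6 and the alkene between C2 and C3; no rings have to be joined and no chain built, so the task is to place four contiguous stereocentres (C4, C5, C6, C1) and to tell five oxygens apart. The C5 and C6 hydroxyls are cis, and the benzoates at C1 and C4 both lie on the opposite face, cis to each other across the alkene. Once the C5/C6 diol is tied into a five-membered ring it shields one face and can dictate both C1 and C4, but nothing in the molecule can dictate the diol itself, so its absolute configuration must come from outside; the nearest chiral-pool relative, the ipso,ortho-dihydrodiol made from benzoic acid by microbial oxidation, is assigned (1S,2R) and would lead into the mirror-image series. C6 is a fully substituted carbinol carbon, which excludes its late creation by carbonyl reduction but protects every ring intermediate that contains it against aromatisation. The fragile groups are the two allylic benzoates, which can ionise, eliminate and above all migrate: the C1 benzoate is cis-1,3 to the C7 hydroxyl and the C4 benzoate is next to the C5 hydroxyl, so base or fluoride after esterification is excluded and the esters should come late. The feature that opens the route is the environment of C6: a carbinol carbon bearing one exocyclic carbon and flanked in the ring by C1 and C5 is C4 of a 4-hydroxy-4-(oxymethyl)cyclohexa-2,5-dienone (para-quinol 4), an achiral compound whose two enone arms become the C5 side and the C1–C2–C3 side. In that quinol the C6 hydroxyl can deliver the C5 oxygen through a two-atom tether, which reduces the cis-diol to a choice between two enantiotopic arms; the remaining C1(O)–C2=C3–C4(O) unit with both oxygens on one face is the signature of a 1,3-diene that has taken up dioxygen.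

## Retrosynthesis

**16 from 15.** The last cut removes the protecting groups: the O–Si bond at C7 and the two ketal C–O bonds at C5 and C6. Both groups in 15 were chosen to fall in one acidic operation; a more robust silyl ether would need fluoride and would expose the C1 benzoate to the freshly liberated C7 alkoxide. 15 differs from 16 only by these groups. The forward step must hydrolyse a cis-fused ketal flanked by two electron-poor carbinol carbons without ionising the allylic esters.

**15 from 13 and 14.** The two ester C–O bonds are cut next. In 13 the hydroxyls at C1 and C4 are the only free ones, so no selectivity is asked of the acylation. Placing the esters after the last redox and organometallic step keeps them away from amide bases, hydride sources and zerovalent palladium. The forward reaction must drive two hindered secondary allylic alcohols (C1 is neopentyl-like) to full conversion.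

**13 from 11 through 12.** The C1–O and C4–O bonds are cut together: a cis-ene-1,4-diol is the reduction product of the bicyclic endoperoxide 12, which is the [4+2] adduct of diene 11 with singlet oxygen. The neighbouring disconnection keeps the C3 carbonyl of 9 and brings in the oxygens one at a time (α′-oxidation at C4, epoxidation of C1=C2, hydrazine-induced transposition). That costs about three more operations, three separate facial decisions and a temporary group on the C4 oxygen. The cycloaddition forms both bonds suprafacially, so the cis relation of C1–O and C4–O is automatic and only one question remains: attack anti to the dioxolane, although the C6 arm sits on that face. 11 is simpler than 13 by two stereocentres and two oxygens.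

**11 from 9 through 10.** The diene is reached by removing the C3 oxygen of enone 9: the C3–H bond goes back to the C3–O triflate 10, and the C3=C4 double bond to enolisation of 9 towards C4. This is preferred to 1,2-reduction and dehydration, which takes one step more and passes through an ionisable allylic derivative (kept in reserve). Regiochemistry is not in doubt, since C4 carries the only acidic hydrogens of 9 and the quaternary C6 excludes γ-deprotonation. The forward reactions must achieve O-sulfonylation faster than β-elimination of the C5 oxygen, and a hydride reduction mild enough for a diene of this type.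

**9 from 7 through 8.** Only the diol protecting group changes: the two B–O bonds of 7 are exchanged for the two C–O bonds of an isopropylidene ketal. The arylboronate would not survive the amide base, the palladium hydride chemistry or the peroxide stage, whereas the ketal does and supplies the facial bias used later. The forward step must pass boron to a scavenging diol and ketalise the released diol 8 in one pot under mild acid, because base would reopen the β-oxygenated enone.

**7 from 4 and 5 through 6.** This is the strategic cut: the C5–O bond, together with the B–O bond to the C6 oxygen. It turns a bicyclic compound with two stereocentres into the achiral quinol 4 and the commodity boronic acid 5. Other ways to the same diol are worse: cis-dihydroxylation would need a C5=C6 alkene inside a cyclohexadienone, which is only a tautomer of a phenol, and intermolecular addition of an oxygen nucleophile to 4 would give the trans relation. The forward reaction must distinguish two enantiotopic enone arms; the tether through boron (hemiester 6) settles regiochemistry, cis ring fusion and mono-addition.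

**4 from 3.** The C6–O bond of the tertiary carbinol is cut by re-aromatising: 4 is the product of oxidative hydroxylation of phenol 3 at its substituted para carbon. The silyl ether on C7 is needed here for three reasons: it blocks loss of formaldehyde from the quinol, it keeps a second hydroxyl from capturing boron in the key step, and it leaves with the ketal at the end. The forward step must be a clean two-electron oxidation at the ring, not at the benzylic position.

**3 from 1 and 2.** The O–Si bond is cut to two commercial materials. The forward step only has to silylate the aliphatic hydroxyl of 1 in preference to the phenol.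

## Roads not taken

**Alternative 1:** The cut is the C1–C6 ring bond, opened in the retro-Claisen sense. Cyclohexene carbaldehyde A1 (C1 and C4 benzoates, C5 and C6 PMB ethers, C7 as the aldehyde) goes back to the carbohydrate-derived 2-alkoxyglycal A2, which carries an (E)-2-(benzoyloxy)vinyl group at sugar C5. Heating A2 should break the ring O–C5 bond and join glycal C2 to the enol ester carbon.
- Merits: C4 and C5 come from the sugar (the D-gluco pattern maps correctly onto 16), the quaternary C6 arises by intramolecular chirality transfer, both ring benzoates are present before the carbocycle exists, and only aldehyde reduction and ether cleavage follow.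
- Weak points: A2 needs a long carbohydrate sequence (2-oxyglycal, C6 oxidation, one-carbon extension, geometrically pure enol benzoate). The C1 configuration depends entirely on that enol geometry expressed through a ring-constrained boat-like transition state. Glycal rearrangements of this type need temperatures at which allylic and enol esters are not innocent. Reduction of the neopentyl aldehyde in A1 generates exactly the C7 alkoxide that invites migration of the C1 benzoate.
- Comparison: in absolute stereocontrol this road is at least as good as the chosen one, since it needs no catalyst development. The chosen plan sets against it a three-step achiral precursor, access to either enantiomer, no step above 60 °C, and esters that never meet a basic or nucleophilic reagent.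

**Alternative 2:** The cut is the C1–C2 bond. Cyclohexenol A3 (free C1 hydroxyl, C4 benzoate, C5/C6 acetonide, C7 silyl ether) is opened to the acyclic (Z)-iodoalkene aldehyde A4. CrCl2 with catalytic NiCl2 should convert the vinyl iodide into an alkenylchromium species that adds to the C1 aldehyde (Nozaki–Hiyama–Kishi reaction), closing the ring and creating the C1 carbinol.
- Merits: mild and chemoselective; the C4 benzoate is already in place and C1 emerges as a free alcohol, so the two esters are differentiated; a wrong C1 epimer could be inverted during esterification.
- Weak points: C4, C5 and C6, including the tertiary ether, must be assembled in an open chain before the key step, a sequence longer than the whole chosen route. The aldehyde is neopentyl, and C1 selectivity rests on the conformation of a forming ring that carries a cis-fused ketal, which cannot be predicted with confidence. A large excess of divalent chromium is consumed.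
- Comparison: once the ring is closed this road is as short as the chosen one and better at differentiating the two esters. The chosen plan answers with a much shorter approach to the ring, with C1 and C4 set in one suprafacial event, and with catalysis in place of a stoichiometric metal at the key step.

**Alternative 3:** Two ring bonds, C1–C6 and C4–C5, are cut in the retro-Diels–Alder sense. Cyclohexa-1,4-diene carbaldehyde A5 goes back to (1E,3E)-buta-1,3-diene-1,4-diyl dibenzoate A6 and propynal A7. A chiral oxazaborolidinium Lewis acid should combine A6 and A7 so that both benzoates, their cis relation and the carbocycle arise at once; aldehyde reduction and cis-dihydroxylation of C5=C6 anti to both esters would finish.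
- Merits: maximal convergence, roughly half the step count of the chosen route on paper, and C1/C4 stereochemistry from diene geometry alone.
- Weak points: a 1,4-diacyloxydiene is a poor diene and ynals are little-tested partners for this catalyst class, so rate and enantioselectivity are both open. A5 is a 1,4-cyclohexadiene with two allylic benzoates and a formyl group and can aromatise by losing one ester under the Lewis acid that forms it. The later dihydroxylation must pick the enal-derived trisubstituted alkene over C2=C3, and the C7 alcohol again appears next to the C1 benzoate.
- Comparison: this road is clearly better in step count and convergence. The chosen plan sets against it that none of its intermediates can aromatise (C6 is quaternary from 4 onwards), that each step is a known reaction type on the substrate class at hand, and that the esters are added when only an acidic deprotection remains.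

Key step: step 3

Assumption: which pseudoenantiomer of the cinchona amine–thiourea delivers the (3aS,7aS) adduct 7 cannot be predicted for this quinol; the quinidine-derived catalyst is written, and the quinine-derived one takes its place if the sense of induction proves opposite.

## Route

Step 1
Reactants: 1 4-hydroxybenzyl alcohol; 2 tert-butyl(chloro)dimethylsilane
Product: 3 4-({[tert-butyl(dimethyl)silyl]oxy}methyl)phenol
Conditions: 2 (1.05 equiv), imidazole, DMF, 0 °C
Reagents that add atoms: none
Why: Silyl ether formation; under imidazole the primary aliphatic hydroxyl is silylated faster than the undeprotonated phenol, and any aryl silyl ether that forms is the more labile one and can be cleaved selectively by brief K2CO3/MeOH treatment during work-up.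

Step 2
Reactants: 3 4-({[tert-butyl(dimethyl)silyl]oxy}methyl)phenol
Product: 4 4-({[tert-butyl(dimethyl)silyl]oxy}methyl)-4-hydroxycyclohexa-2,5-dien-1-one
Conditions: PhI(OAc)2 (1.1 equiv), MeCN–H2O (3:1), 0 °C
Reagents that add atoms: water, O
Why: Oxidative dearomatisation of a para-substituted phenol by a trivalent iodine reagent: the aryloxy-iodane loses iodobenzene and water is captured at the substituted para carbon, giving the achiral para-quinol. The silyl ether blocks the retro-aldol loss of formaldehyde that is open to a free hydroxymethyl quinol.

Step 3
Reactants: 4 4-({[tert-butyl(dimethyl)silyl]oxy}methyl)-4-hydroxycyclohexa-2,5-dien-1-one; 5 phenylboronic acid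
Product: 7 (3aS,7aS)-7a-({[tert-butyl(dimethyl)silyl]oxy}methyl)-2-phenyl-3a,7a-dihydro-1,3,2-benzodioxaborol-5(4H)-one, via boronic acid hemiester 6 (not isolated)
Conditions: 5 (1.2 equiv), 1-[3,5-bis(trifluoromethyl)phenyl]-3-[(9R)-6′-methoxycinchonan-9-yl]thiourea (10 mol%), 4 Å molecular sieves, toluene, rt
Reagents that add atoms: none
Why: The free tertiary hydroxyl of 4 condenses reversibly with 5 (water taken up by the sieves) to hemiester 6, whose remaining B–OH is the nucleophile; the quinuclidine nitrogen of the catalyst activates this B–OH as a general base while the thiourea hydrogen-bonds the dienone carbonyl, the boron-bound oxygen adds to the β-carbon C5 of one enone arm, and the resulting enol is protonated at C4. The closest known reaction type is the amine–thiourea-catalysed oxa-Michael addition of boronic acid hemiesters to γ-hydroxy enones, together with the tethered oxa-Michael desymmetrisation of para-quinols under chiral Brønsted acids. The 1,3,2-dioxaborolane ring closes by 5-exo-trig attack of oxygen on C5. The two-atom O–B tether can reach C5 only from the face that carries the C6 oxygen, so the ring fusion is necessarily cis and the relative configuration of C5 and C6 is fixed by the substrate. Which of the two enantiotopic arms is attacked decides the absolute configuration of both new stereocentres at once (C5 directly, C6 because it becomes stereogenic when its two arms are made different), and this choice rests on the catalyst alone. The step therefore needs group selectivity between enantiotopic enone arms (catalyst), cis delivery (tether) and mono-addition, the last secured because the cyclised boronate has no B–OH left for the second arm and the C7 hydroxyl is silylated. The reaction must be run under kinetic control and stopped at full conversion, since base-mediated retro-addition would erode the enantiomeric purity.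

Step 4
Reactants: 7 (3aS,7aS)-7a-({[tert-butyl(dimethyl)silyl]oxy}methyl)-2-phenyl-3a,7a-dihydro-1,3,2-benzodioxaborol-5(4H)-one
Product: 9 (3aS,7aS)-7a-({[tert-butyl(dimethyl)silyl]oxy}methyl)-2,2-dimethyl-3a,7a-dihydro-1,3-benzodioxol-5(4H)-one, via free cis-diol 8 (not isolated)
Conditions: pinacol (1.5 equiv), 2,2-dimethoxypropane, PPTS (10 mol%), acetone, rt
Reagents that add atoms: 2,2-dimethoxypropane, COC(C)(C)OC
Why: Boronate transesterification followed by ketalisation in one pot: pinacol takes up boron as the more stable pinacol boronate and the released cis-diol 8 is trapped as the isopropylidene ketal. The medium is mildly acidic and base-free, so the β-oxygenated enone does not reopen, and no bond to C5 or C6 is broken.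

Step 5
Reactants: 9 (3aS,7aS)-7a-({[tert-butyl(dimethyl)silyl]oxy}methyl)-2,2-dimethyl-3a,7a-dihydro-1,3-benzodioxol-5(4H)-one
Product: 10 (3aS,7aS)-7a-({[tert-butyl(dimethyl)silyl]oxy}methyl)-2,2-dimethyl-3a,7a-dihydro-1,3-benzodioxol-5-yl trifluoromethanesulfonate
Conditions: LiN(SiMe3)2 (1.1 equiv), THF, −78 °C; then N-(5-chloropyridin-2-yl)-1,1,1-trifluoro-N-(trifluoromethylsulfonyl)methanesulfonamide, −78 → −40 °C
Reagents that add atoms: N-(5-chloropyridin-2-yl)-1,1,1-trifluoro-N-(trifluoromethylsulfonyl)methanesulfonamide (Comins' reagent), O=S(=O)(N(c1ccc(Cl)cn1)S(=O)(=O)C(F)(F)F)C(F)(F)F
Why: Kinetic α′-deprotonation of a cyclohexenone and O-sulfonylation of the cross-conjugated lithium dienolate (enol triflate formation); C4 holds the only acidic hydrogens because C6 is quaternary. Low temperature and a fast triflating agent are chosen so that trapping outruns β-elimination of the C5 oxygen; the stereocentres are not involved.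

Step 6
Reactants: 10 (3aS,7aS)-7a-({[tert-butyl(dimethyl)silyl]oxy}methyl)-2,2-dimethyl-3a,7a-dihydro-1,3-benzodioxol-5-yl trifluoromethanesulfonate
Product: 11 (3aS,7aS)-3a-({[tert-butyl(dimethyl)silyl]oxy}methyl)-2,2-dimethyl-3a,7a-dihydro-1,3-benzodioxole
Conditions: Pd(OAc)2 (5 mol%), PPh3 (10 mol%), HCO2H, Bu3N, DMF, 40 °C
Reagents that add atoms: none
Why: Palladium-catalysed formate reduction of an enol triflate: oxidative addition to zerovalent palladium, exchange of triflate for formate, loss of CO2 to a palladium hydride and reductive elimination give the C3–H bond and the 1,3-diene. C5 and C6 are untouched.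

Step 7
Reactants: 11 (3aS,7aS)-3a-({[tert-butyl(dimethyl)silyl]oxy}methyl)-2,2-dimethyl-3a,7a-dihydro-1,3-benzodioxole
Product: 13 (3aR,4S,7R,7aS)-3a-({[tert-butyl(dimethyl)silyl]oxy}methyl)-2,2-dimethyl-3a,4,7,7a-tetrahydro-1,3-benzodioxole-4,7-diol, via endoperoxide 12 (not isolated)
Conditions: O2, visible light, 5,10,15,20-tetraphenylporphyrin (1 mol%), CH2Cl2, −20 °C; then thiourea, MeOH, rt
Reagents that add atoms: dioxygen, O=O
Why: Sensitised photooxygenation, a [4+2] cycloaddition of singlet oxygen to the cyclohexa-1,3-diene, followed by thiourea reduction of the O–O bond with retention at both carbons. The dienophile should approach the face opposite the cis-fused dioxolane, as is usual for acetonides of cyclohexadiene cis-diols, so C1–O and C4–O are both set anti to the C5/C6 oxygens and cis to each other.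

Step 8
Reactants: 13 (3aR,4S,7R,7aS)-3a-({[tert-butyl(dimethyl)silyl]oxy}methyl)-2,2-dimethyl-3a,4,7,7a-tetrahydro-1,3-benzodioxole-4,7-diol; 14 benzoyl chloride
Product: 15 (3aR,4S,7R,7aS)-3a-({[tert-butyl(dimethyl)silyl]oxy}methyl)-2,2-dimethyl-3a,4,7,7a-tetrahydro-1,3-benzodioxole-4,7-diyl dibenzoate
Conditions: 14 (3 equiv), pyridine, DMAP (cat.), CH2Cl2, 0 °C → rt
Reagents that add atoms: none
Why: DMAP-catalysed acylation of the only two free hydroxyls. The C–O bonds at C1 and C4 are not broken, so both configurations are retained.

Step 9
Reactants: 15 (3aR,4S,7R,7aS)-3a-({[tert-butyl(dimethyl)silyl]oxy}methyl)-2,2-dimethyl-3a,4,7,7a-tetrahydro-1,3-benzodioxole-4,7-diyl dibenzoate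
Product: 16 (1S,4R,5S,6S)-5,6-dihydroxy-6-(hydroxymethyl)cyclohex-2-ene-1,4-diyl dibenzoate
Conditions: TFA–H2O (9:1), 0 °C → rt
Reagents that add atoms: none
Why: Acid hydrolysis of the isopropylidene ketal and acid cleavage of the primary silyl ether in one operation (global deprotection). Acid is used in place of fluoride or base because the C1 benzoate is cis-1,3 to the liberated C7 hydroxyl and would migrate under basic conditions; no stereocentre is touched.

## Compound list

1 | 4-hydroxybenzyl alcohol | OCc1ccc(O)cc1 | starting material
2 | tert-butyl(chloro)dimethylsilane | CC(C)(C)[Si](C)(C)Cl | starting material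
3 | 4-({[tert-butyl(dimethyl)silyl]oxy}methyl)phenol | CC(C)(C)[Si](C)(C)OCc1ccc(O)cc1 | intermediate
4 | 4-({[tert-butyl(dimethyl)silyl]oxy}methyl)-4-hydroxycyclohexa-2,5-dien-1-one (achiral para-quinol) | O=C1C=CC(O)(CO[Si](C)(C)C(C)(C)C)C=C1 | intermediate
5 | phenylboronic acid | OB(O)c1ccccc1 | starting material
6 | boronic acid hemiester of 4 at the tertiary oxygen, [1-({[tert-butyl(dimethyl)silyl]oxy}methyl)-4-oxocyclohexa-2,5-dien-1-yl] hydrogen phenylboronate (formed in the flask) | O=C1C=CC(CO[Si](C)(C)C(C)(C)C)(OB(O)c2ccccc2)C=C1 | intermediate
7 | (3aS,7aS)-7a-({[tert-butyl(dimethyl)silyl]oxy}methyl)-2-phenyl-3a,7a-dihydro-1,3,2-benzodioxaborol-5(4H)-one (cis-fused; C3 ketone, C1=C2, C4 methylene in target numbering) | O=C1C=C[C@@]2(CO[Si](C)(C)C(C)(C)C)OB(c3ccccc3)O[C@H]2C1 | intermediate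
8 | (4S,5S)-4-({[tert-butyl(dimethyl)silyl]oxy}methyl)-4,5-dihydroxycyclohex-2-en-1-one (cis-diol, formed in the flask) | O=C1C=C[C@](O)(CO[Si](C)(C)C(C)(C)C)[C@@H](O)C1 | intermediate
9 | (3aS,7aS)-7a-({[tert-butyl(dimethyl)silyl]oxy}methyl)-2,2-dimethyl-3a,7a-dihydro-1,3-benzodioxol-5(4H)-one | O=C1C=C[C@@]2(CO[Si](C)(C)C(C)(C)C)OC(C)(C)O[C@H]2C1 | intermediate
10 | (3aS,7aS)-7a-({[tert-butyl(dimethyl)silyl]oxy}methyl)-2,2-dimethyl-3a,7a-dihydro-1,3-benzodioxol-5-yl trifluoromethanesulfonate (C1=C2 and C3=C4, triflate on C3) | FC(F)(F)S(=O)(=O)OC1=C[C@@H]2OC(C)(C)O[C@]2(CO[Si](C)(C)C(C)(C)C)C=C1 | intermediate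
11 | (3aS,7aS)-3a-({[tert-butyl(dimethyl)silyl]oxy}methyl)-2,2-dimethyl-3a,7a-dihydro-1,3-benzodioxole (C1=C2–C3=C4 diene) | C1=C[C@@H]2OC(C)(C)O[C@]2(CO[Si](C)(C)C(C)(C)C)C=C1 | intermediate
12 | endoperoxide of 11: 2,3-dioxabicyclo[2.2.2]oct-5-ene core with the O–O bridge from C1 to C4 on the face opposite the dioxolane (C1 S, C4 R, C5 S, C6 S in target numbering; formed in the flask) | CC1(C)O[C@H]2[C@H]3C=C[C@H](OO3)[C@@]2(CO[Si](C)(C)C(C)(C)C)O1 | intermediate
13 | (3aR,4S,7R,7aS)-3a-({[tert-butyl(dimethyl)silyl]oxy}methyl)-2,2-dimethyl-3a,4,7,7a-tetrahydro-1,3-benzodioxole-4,7-diol (C1 and C4 hydroxyls cis to each other, trans to the dioxolane oxygens) | CC1(C)O[C@H]2[C@H](O)C=C[C@H](O)[C@@]2(CO[Si](C)(C)C(C)(C)C)O1 | intermediate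
14 | benzoyl chloride | O=C(Cl)c1ccccc1 | starting material
15 | (3aR,4S,7R,7aS)-3a-({[tert-butyl(dimethyl)silyl]oxy}methyl)-2,2-dimethyl-3a,4,7,7a-tetrahydro-1,3-benzodioxole-4,7-diyl dibenzoate | CC1(C)O[C@H]2[C@H](OC(=O)c3ccccc3)C=C[C@H](OC(=O)c3ccccc3)[C@@]2(CO[Si](C)(C)C(C)(C)C)O1 | intermediate
16 | (1S,4R,5S,6S)-5,6-dihydroxy-6-(hydroxymethyl)cyclohex-2-ene-1,4-diyl dibenzoate | O=C(O[C@H]1C=C[C@@H](OC(=O)c2ccccc2)[C@H](O)[C@@]1(O)CO)c1ccccc1 | target

## Step count and risk

Total: 9 steps. Longest linear sequence: 9 steps, from 1 to 16; the route is fully linear, with 2, 5 and 14 entering as reagents-in-kind.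

**Step 3 (key step).**
- What may go wrong: insufficient discrimination between the two enantiotopic enone arms, since the flat dienone offers the catalyst little besides its carbonyl to bind; a background addition promoted by any achiral base; slow hemiester formation at the hindered tertiary hydroxyl; erosion of enantiomeric purity by reversible ring opening.
- Fallback (sets out from 4, returns at 9): both the tether and the mode of activation are changed. 4 is treated with 2-methylpropanal and a chiral BINOL-derived phosphoric acid bearing 2,4,6-triisopropylphenyl groups at the 3,3′ positions. Hemiacetal formation at the tertiary hydroxyl and acid-catalysed intramolecular oxa-Michael addition should give the cis-fused 2-isopropyl-1,3-dioxolane enone F1, with the same C5–O bond and the same ring-fusion stereocentres. The acetal carbon is drawn with the isopropyl group on the convex face and is lost in the next operation. Acid-catalysed acetal exchange of F1 in acetone with a large excess of 2,2-dimethoxypropane then leads to 9, the aldehyde leaving as its dimethyl acetal. Which antipode of the acid is needed has again to be found by experiment.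

**Step 5.**
- What may go wrong: β-elimination of the C5 oxygen from the cross-conjugated dienolate (retro-oxa-Michael), which opens the dioxolane and returns achiral dienone material in competition with O-sulfonylation.
- Fallback (sets out from 9, returns at 11): no enolate is formed. 1,2-Reduction of 9 under Luche conditions (NaBH4, CeCl3·7H2O, MeOH, −78 °C) gives the allylic alcohol F2. Hydride is expected on the convex face, placing the C3 hydroxyl cis to the dioxolane oxygens, though either epimer can be used. Acylation with methyl chloroformate and pyridine gives the methyl carbonate F3. Palladium-catalysed elimination (Pd(OAc)2, PBu3, THF, 60 °C) ionises F3 to the π-allyl complex spanning C1–C3; β-hydride loss from C4, the only neighbouring carbon that bears hydrogen, gives 11.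

**Step 7.**
- What may go wrong: loss of facial selectivity, because the face that must be attacked carries the silyloxymethyl group of C6; isomerisation of the endoperoxide to a hydroxy enone (Kornblum–DeLaMare pathway) before it is reduced; Diels–Alder dimerisation of the diene before oxygenation.
- Fallback (sets out from 11, returns at 15): the two oxygens are installed one at a time by stereospecific steps. Peracid epoxidation of the less hindered C3=C4 double bond anti to the adjacent dioxolane oxygen (mCPBA, NaHCO3, CH2Cl2, 0 °C) gives the vinyl epoxide F4. Zerovalent palladium (Pd(PPh3)4, THF) opens it with inversion, and benzoic acid attacks the π-allyl complex at C1 anti to the metal. The resulting cis-hydroxy benzoate F5 therefore carries the C4 hydroxyl and the C1 benzoate on the face of the former epoxide oxygen. Benzoylation of the remaining hydroxyl with 14 as in step 8 gives 15.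

**Step 4.**
- What may go wrong: incomplete transfer of boron to pinacol, acid-promoted β-elimination of the C5 oxygen from the liberated hydroxy enone, or partial loss of the silyl ether.
- Fallback (sets out from 7, returns at 9; it makes no compound outside the list, entry F0): boron is excised oxidatively instead of exchanged. Aqueous H2O2 in pH 7 phosphate buffer/THF at 0 °C converts the aryl–boron bond into phenol and boric acid and releases diol 8. At neutral pH the concentration of hydroperoxide anion is too low for epoxidation of the enone. 8 is isolated and ketalised under kinetic conditions with 2-methoxypropene and PPTS in CH2Cl2 to give 9.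

**Step 2.**
- What may go wrong: oxidation at the benzylic position instead of the ring (loss of a benzylic proton from the oxidised phenol to a quinone methide that ends as the aldehyde), and over-oxidation of the quinol.
- Fallback (sets out from 3, returns at 4): dearomatisation by singlet oxygen in place of a two-electron iodine oxidant. KHSO5 (as 2KHSO5·KHSO4·K2SO4) with NaHCO3 in aqueous MeCN generates singlet oxygen, which adds to the phenol to give the para-peroxyquinol F6. Reduction of the hydroperoxide with PPh3 gives 4.

## Further compounds

F1 | step 3 | (3aS,7aS)-7a-({[tert-butyl(dimethyl)silyl]oxy}methyl)-2-(propan-2-yl)-3a,7a-dihydro-1,3-benzodioxol-5(4H)-one (acetal epimer with isopropyl on the convex face) | O=C1C=C[C@@]2(CO[Si](C)(C)C(C)(C)C)O[C@H](C(C)C)O[C@H]2C1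
F2 | step 5 | (3aS,7aS)-7a-({[tert-butyl(dimethyl)silyl]oxy}methyl)-2,2-dimethyl-3a,4,5,7a-tetrahydro-1,3-benzodioxol-5-ol (hydroxyl cis to the dioxolane oxygens) | O[C@H]1C=C[C@@]2(CO[Si](C)(C)C(C)(C)C)OC(C)(C)O[C@H]2C1
F3 | step 5 | methyl carbonate of F2 | COC(=O)O[C@H]1C=C[C@@]2(CO[Si](C)(C)C(C)(C)C)OC(C)(C)O[C@H]2C1
F4 | step 7 | 3,4-epoxide of 11 (target numbering), oxirane oxygen anti to the dioxolane | C1=C[C@H]2O[C@H]2[C@@H]2OC(C)(C)O[C@]12CO[Si](C)(C)C(C)(C)C
F5 | step 7 | C1 monobenzoate of 13 (C4 hydroxyl free) | CC1(C)O[C@H]2[C@H](O)C=C[C@H](OC(=O)c3ccccc3)[C@@]2(CO[Si](C)(C)C(C)(C)C)O1
F0 | step 4 | none | none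
F6 | step 2 | 4-({[tert-butyl(dimethyl)silyl]oxy}methyl)-4-hydroperoxycyclohexa-2,5-dien-1-one | O=C1C=CC(OO)(CO[Si](C)(C)C(C)(C)C)C=C1
A1 | alternative 1 | 6-formyl-5,6-bis[(4-methoxybenzyl)oxy]cyclohex-2-ene-1,4-diyl dibenzoate (target configuration at C1, C4, C5, C6) | O=C(O[C@H]1C=C[C@@H](OC(=O)c2ccccc2)[C@H](OCc2ccc(OC)cc2)[C@@]1(OCc1ccc(OC)cc1)C=O)c1ccccc1
A2 | alternative 1 | D-gluco 2-[(4-methoxybenzyl)oxy]glycal with 3-O-PMB, 4-O-benzoyl and an (E)-2-(benzoyloxy)vinyl group at C5 | O=C(O/C=C/[C@H]1OC=C(OCc2ccc(OC)cc2)[C@@H](OCc2ccc(OC)cc2)[C@@H]1OC(=O)c1ccccc1)c1ccccc1
A3 | alternative 2 | cyclohexenol with free C1 hydroxyl, C4 benzoate, C5/C6 acetonide and C7 TBS ether | O[C@H]1C=C[C@@H](OC(=O)c2ccccc2)[C@@H]2OC(C)(C)O[C@]12CO[Si](C)(C)C(C)(C)C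
A4 | alternative 2 | acyclic (Z)-iodoalkene aldehyde: C1 formyl on the quaternary dioxolane carbon C6, C4 benzoate, C2=C3 (Z) with iodine on C2 | O=C[C@@]1(CO[Si](C)(C)C(C)(C)C)OC(C)(C)O[C@H]1[C@H](OC(=O)c1ccccc1)/C=C\I
A5 | alternative 3 | cis-3,6-bis(benzoyloxy)cyclohexa-1,4-diene-1-carbaldehyde | O=C(O[C@H]1C=C[C@@H](OC(=O)c2ccccc2)C=C1C=O)c1ccccc1
A6 | alternative 3 | (1E,3E)-buta-1,3-diene-1,4-diyl dibenzoate | O=C(O/C=C/C=C/OC(=O)c1ccccc1)c1ccccc1
A7 | alternative 3 | propynal | C#CC=O
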